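**Assumptions and remarks on the chemistry**

- Ring compounds carry labdane numbering: ring A = C1–C5 and C10, ring B = C5–C10, C17 on C8, C18/C19 on C4, C20 on C10, side chain C11–C16 on C9. The target is read as (5S,6S,7S,10S)-6β,7α-diacetoxylabda-8,13(Z)-dien-15-ol.
- The cyclisation precursor 8 is (5S,6S) by the CIP rules. The carvone stereocentre is untouched in space, but the new quaternary neighbour outranks isopropenyl, so its descriptor changes from R to S.
- The 2-sulfonylallyl unit is not drawn from allyl phenyl sulfone, whose sulfur sits on the terminal carbon of the allyl group and is not moved to the central carbon by any simple operation. It is built from phenyl vinyl sulfone and formaldehyde.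
- (Z)-3-Methylpent-2-en-4-yn-1-ol, if coupled as its acetylide, would leave a C11≡C12 triple bond that is hard to saturate selectively next to the Z-alkene. It is therefore converted into a saturated C11 nucleophile before coupling.
- A 6,7-dione is avoided. It would enolise towards C5 and erase that stereocentre, so C7 is reduced and inverted before C6 is oxidised.
- Commercial (Z)-3-methylpent-2-en-4-yn-1-ol is taken as the pure Z isomer.

## Structural features

The target is a labdane: a trans-fused decalin (rings A and B) with a gem-dimethyl carbon at C4, an angular methyl on C10 and a tetrasubstituted C8=C9 alkene that carries a methyl on C8 and, on C9, a five-carbon chain ending in a (Z)-trisubstituted allylic alcohol (C13=C14, C15–OH). Four contiguous stereocentres run C10–C5–C6–C7: quaternary C10 (methyl β), C5 (hydrogen α), C6 (acetoxy β, axial) and C7 (acetoxy α, pseudo-axial and allylic). The two acetates are trans-diaxial, and the C6 oxygen sits on the β face beside the C10 methyl and the β-methyl on C4, so it is best set by hydride attack on a C6 ketone from the open α face and not by an oxygen reagent coming from the β face. Fragile elements are the ionisable allylic C7 acetate, the base-labile esters, the primary allylic alcohol and the Z geometry of C13=C14, which must not meet isomerising or hydrogenating conditions once it is near other alkenes. The real difficulty is twofold: the quaternary C10 beside C5 in a trans fusion that also holds the quaternary C4, and the anti C6/C7 dioxygenation next to a tetrasubstituted alkene carrying the side chain. The key step exploits the fact that ring B, with C5, the C8 methyl and a carbonyl at C9, is (R)-carvone, whose isopropenyl carbon is C4. Hydrogen-atom transfer therefore makes a tertiary C4 radical that closes ring A onto C3 of a 2-sulfonylallyl arm on C10 and creates the gem-dimethyl carbon in the same event.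

## Logic of the disconnections

**28 ⇒ 27 ⇒ 26.** The O–Si bond at C15 and the acyl C–O bond at C6 are cut last. One silyl ether carries the primary alcohol through organometallic, reductive and oxidative steps, and the hindered axial C6 hydroxyl is esterified only when nothing else is free. The forward steps need a non-basic desilylation that leaves two acetates alone, and a forcing but neutral acetylation.

**26 ⇒ 25 ⇒ 24.** The C6–H bond is cut, tracing the β C6–O bond of 26 to the carbonyl of 25, and 25 to 24. This turns a C–O bond that cannot be made from the β face into a facial choice dictated by the two syn-axial methyls. The demand is that 25, whose C7–H is allylic and α to the carbonyl, is made and reduced under near-neutral conditions.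

**24 ⇒ 23 ⇒ 22.** The C7–O ester bond is cut with inversion, and the C7–H bond of 23 is traced to the carbonyl of 22. Small hydrides should give the pseudo-equatorial 7β-alcohol, so the axial 7α-acetate is best installed by displacement at the activated allylic carbon. The forward step must activate C7–OH rather than C6–OH and must go by substitution rather than elimination.

**22 ⇒ 20.** The C6–O bond is cut back to 21, the enolate of 20. This reduces the dioxygenation problem to one enone. It requires kinetic deprotonation at C6 rather than at C11, and oxygen delivery from the α face.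

**20 ⇒ 19 ⇒ 18.** 20 is recognised as the 1,3-oxidative transposition product of 19, and the C2–H bond of 19 is traced to the C2–S bond of 18. The carvone enone pattern is thereby kept to the end of skeleton building. The sulfone must be removed while no enone is present, and the chromate shift must outrun dehydration.

**18 ⇒ 9 + 15.** The C9–C11 bond is cut. The whole side chain, with its Z alkene and protected alcohol, arrives in one convergent step as an sp3 nucleophile. This requires 1,2-addition to a carbonyl flanked by a quaternary carbon, with a reagent of low basicity so that the sulfone α-hydrogen is tolerated.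

**9 ⇒ 8.** The C3–C4 bond is cut, opening ring A. The decalin with both quaternary carbons is simplified to a monocyclic cyclohexenone whose C5 and C10 configurations are already correct. The forward step needs a tertiary radical at C4 and a 6-endo acceptor, which the sulfone on C2 provides.

**8 ⇒ 6 + 3, 6 ⇒ 4.** The C1–C10 and C10–C20 bonds are cut. Two successive enolate alkylations on the same α′ carbon build the quaternary centre. The second, larger electrophile must enter anti to the isopropenyl group.

**3 ⇒ 2 ⇒ 1.** The C–Br bond and the C–C bond to the hydroxymethyl carbon are cut. The sulfonyl group must sit on the central carbon of the allyl unit, which an α-hydroxymethylation of 1 provides directly.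

**15 ⇒ 14 ⇒ 12 ⇒ 11 ⇒ 10.** The C–I and C–O bonds at C11 and two C–H bonds at C11/C12 are cut. The Z alkene is bought, not made. The forward steps need selective semi-reduction of the alkyne and hydroboration of the resulting terminal vinyl group only.

## Other disconnections considered

Alternative 1: Both C5–C10 and C3–C4 are cut, opening rings A and B to the acyclic polyenone A1. In A1 a C3=C2–C1=C10 diene is tied through C9=C8–C7–C6 to the β,β-dimethyl enone C5=C4. The forward step is a Me2AlCl-promoted intramolecular Diels–Alder reaction giving A2.

- In its favour: one step would make both rings, both quaternary carbons and the C5/C10 relationship. The side chain, the C8=C9 alkene, the 7α-acetate and a C6 carbonyl are already in place. After A2 only saturation of C1=C2, α-face reduction at C6, acetylation and desilylation remain. On step count after the key step and on the C6/C7 pattern this is better than the chosen plan.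
- Against it: both new bonds end at a carbon that becomes quaternary, and the dienophile is a β,β-disubstituted enone. Facial selectivity would rest on one acetoxy stereocentre that is α to the Lewis-acid-bound ketone and so open to epimerisation or elimination. A1 needs a stereodefined tetrasubstituted alkene and an E-diene, whose assembly would cost much of what the endgame saves. The C1=C2 alkene would have to be hydrogenated beside a Z-trisubstituted one.
- Comparison: a concerted cycloaddition fixes C5/C10 through its transition-state geometry, whereas the chosen plan fixes them through the order of two alkylations on a chiral-pool ring. The latter is the surer control of relative and absolute configuration. Overall step economy is about equal.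

Alternative 2: C9–C10 and C7–C8 are cut, so ring B comes from the ring A siloxydiene A3 (C10=C5 with a 1-siloxyvinyl group supplying C6 and C7) and the ynoyl imide A4 (C8 with its methyl, C9 with C11 as the acyl carbon). The forward step is an enantioselective [4+2] cycloaddition on a chiral bis(oxazoline) complex of Cu(SbF6)2 (divalent copper) giving A5.

- In its favour: C10 is set by a catalyst, so either enantiomer is accessible; here it is better than a chiral-pool route. The C8=C9 alkene and a C6 oxygen arrive with the ring, and both partners are one or two steps from achiral materials.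
- Against it: the diene terminus C10 is fully substituted and twisted by the neighbouring gem-dimethyl carbon, so reactivity and enantioselectivity are both uncertain. C5 is sp2 in A5 and would have to be set later by protonation towards the trans fusion. A5 is a drimane, so five carbons with the Z alkene must still be added at C11, and C7 must still be oxidised with α configuration.
- Comparison: the mechanism is attractive and the start is shorter. The chosen plan is stronger on structure because C5 and C10 are both secure before ring A exists, and it should be shorter overall because its side chain arrives complete.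

Alternative 3: C7–C8 and C8–C9 are cut, removing C8 with its methyl and contracting ring B to the cyclopentene of hydrindene A6. In the forward direction, chloro(methyl)carbenoid from CH3CHCl2 and n-BuLi adds to C7=C9 to give chlorocyclopropane A7. AgOAc in acetic acid then opens A7 to the allyl cation, which acetate captures at C7 to give A8.

- In its favour: one sequence delivers the C8 methyl, the C8=C9 alkene and the axial 7α-acetate anti to a 6β-ester that was placed earlier on the five-membered ring. For the trans-diaxial C6/C7 pattern this is better than the chosen plan, which spends five steps on it.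
- Against it: an enantiopure trans-hydrindene with the quaternary C10 is harder to reach than the decalin. Carbenoid addition to a hindered trisubstituted alkene would give two C8 epimers, and only the one with chlorine endo can open in the disrotatory sense that a six-membered ring allows. The cation could also be trapped at C9 or lose a proton. A8 has only C11 and C12 of the side chain, and its pivalate must be exchanged for acetate beside an acetate.
- Comparison: the cationic ring expansion is stereoelectronically well defined and equal in elegance to the radical closure. The chosen plan is better on step economy for the skeleton and side chain, and weaker on the oxidation pattern.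

Key step: step 5

## Steps

Step 1
Reactants: 1 phenyl vinyl sulfone
Product: 2 2-(phenylsulfonyl)prop-2-en-1-ol
Conditions: aq. HCHO (37%), DABCO (0.3 equiv), THF/H2O, rt
Reagents that add atoms: formaldehyde, C=O
Why: Morita–Baylis–Hillman hydroxymethylation: DABCO adds to the vinyl sulfone, the α-sulfonyl carbanion is trapped by formaldehyde and the amine is expelled; vinyl sulfones are established acceptors and formaldehyde is the most reactive aldehyde partner.

Step 2
Reactants: 2 2-(phenylsulfonyl)prop-2-en-1-ol
Product: 3 3-bromo-2-(phenylsulfonyl)prop-1-ene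
Conditions: PBr3, Et2O, −10 → 0 °C
Reagents that add atoms: phosphorus tribromide, BrP(Br)Br
Why: Standard conversion of a primary allylic alcohol into the bromide, as for 2-(hydroxymethyl)acrylates; the electron-poor alkene does not add HBr in the cold.

Step 3
Reactants: 4 (R)-(−)-carvone
Product: 6 (5R,6RS)-2,6-dimethyl-5-(prop-1-en-2-yl)cyclohex-2-en-1-one (6-methylcarvone), via carvone lithium enolate 5 (not isolated)
Conditions: LiN(iPr)2, THF, −78 °C; MeI, −78 → 0 °C
Reagents that add atoms: iodomethane, CI; lithium diisopropylamide, [Li+].CC(C)[N-]C(C)C (lithium in 5 only)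
Why: Kinetic α′-deprotonation of the enone gives the cross-conjugated enolate, which is C-methylated; the C6 epimers need not be separated because this centre is planarised again in step 4.

Step 4
Reactants: 6 (5R,6RS)-2,6-dimethyl-5-(prop-1-en-2-yl)cyclohex-2-en-1-one (6-methylcarvone); 3 3-bromo-2-(phenylsulfonyl)prop-1-ene
Product: 8 (5S,6S)-2,6-dimethyl-6-[2-(phenylsulfonyl)prop-2-en-1-yl]-5-(prop-1-en-2-yl)cyclohex-2-en-1-one, via 6-methylcarvone lithium enolate 7 (not isolated)
Conditions: LiN(iPr)2, THF, −78 → −20 °C; then 3 (1.3 equiv), −78 °C
Reagents that add atoms: lithium diisopropylamide, [Li+].CC(C)[N-]C(C)C (lithium in 7 only)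
Why: Enolate alkylation by addition–elimination (SN2′) on the 2-sulfonylallyl bromide, which is symmetrical in its two CH2 termini and therefore gives one constitution. The new quaternary centre (labdane C10) is set by approach anti to the pseudo-axial isopropenyl group on the neighbouring carbon, which places the arm trans to isopropenyl and the methyl cis, as a trans-decalin requires.

Step 5
Reactants: 8 (5S,6S)-2,6-dimethyl-6-[2-(phenylsulfonyl)prop-2-en-1-yl]-5-(prop-1-en-2-yl)cyclohex-2-en-1-one
Product: 9 (4aS,8aS)-2,5,5,8a-tetramethyl-7-(phenylsulfonyl)-4a,5,6,7,8,8a-hexahydronaphthalen-1(4H)-one (labdane numbering: 2-phenylsulfonyl-4,4,8,10-tetramethyl-trans-octal-7-en-9-one; C2 epimers)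
Conditions: Fe(acac)3 (0.5 equiv), PhSiH3 (2.5 equiv), EtOH/(CH2OH)2, 60 °C, 0.02 M, degassed
Reagents that add atoms: none
Why: Fe(acac)3 and PhSiH3 in ethanol form an iron hydride (trivalent iron) that transfers a hydrogen atom to the CH2 terminus of the electron-rich 1,1-disubstituted isopropenyl group, which supplies the second C4 methyl and leaves a nucleophilic tertiary C4 radical. This radical adds to C3, the unsubstituted β-carbon of the vinyl sulfone, in a 6-endo-trig closure that forms C3–C4 and ring A (C10, C1, C2, C3, C4, C5); the α-sulfonyl radical at C2 is reduced by divalent iron to the carbanion and protonated by ethanol, returning trivalent iron. The closest known reaction type is the iron-mediated hydrogen-atom-transfer reductive coupling of unactivated alkenes with vinyl sulfones and related acceptors (a Giese addition), including its intramolecular use to build quaternary carbons. 6-endo is preferred over 5-exo because attack at C2 would hit the fully substituted sulfone-bearing carbon against both sterics and polarity, whereas attack at C3 gives the sulfone-stabilised radical. No lasting stereocentre is created: C4 is gem-dimethyl, C2 forms as both epimers and loses its substituent in step 11, and the trans ring fusion is already fixed by C5 and C10 of 8, whose two ring A bonds are both equatorial on ring B. The selectivity needed is hydrogen-atom transfer to the isopropenyl group rather than to the enone or the vinyl sulfone, which the isopropenyl group secures as the most electron-rich and accessible alkene, and the C4 radical has no good alternative acceptor because closure onto the enone β-carbon C7 would make a four-membered ring and attack at C8 is a polarity-mismatched 5-endo process. Dilution and exclusion of air suppress premature reduction and Mukaiyama-type hydration of the C4 radical.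

Step 6
Reactants: 10 (Z)-3-methylpent-2-en-4-yn-1-ol
Product: 11 (Z)-tert-butyldimethyl[(3-methylpent-2-en-4-yn-1-yl)oxy]silane
Conditions: TBSCl, imidazole, CH2Cl2, 0 °C → rt
Reagents that add atoms: tert-butyldimethylsilyl chloride, CC(C)(C)[Si](C)(C)Cl
Why: Routine silylation of a primary alcohol; the silyl ether tolerates organolithium, dissolving-metal, chromium and hydride steps and is removed last with fluoride.

Step 7
Reactants: 11 (Z)-tert-butyldimethyl[(3-methylpent-2-en-4-yn-1-yl)oxy]silane
Product: 12 (Z)-tert-butyldimethyl[(3-methylpenta-2,4-dien-1-yl)oxy]silane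
Conditions: H2 (1 atm), Pd/CaCO3 poisoned with Pb(OAc)2, quinoline, hexane, rt
Reagents that add atoms: none
Why: Semi-hydrogenation of a terminal alkyne on poisoned palladium stops at the vinyl group; the existing trisubstituted Z alkene is neither reduced nor isomerised under these conditions.

Step 8
Reactants: 12 (Z)-tert-butyldimethyl[(3-methylpenta-2,4-dien-1-yl)oxy]silane
Product: 14 (Z)-5-[(tert-butyldimethylsilyl)oxy]-3-methylpent-3-en-1-ol, via B-alkyl-9-borabicyclononane 13 (not isolated)
Conditions: 9-BBN, THF, 0 °C → rt; then aq. NaOH, H2O2, 0 °C
Reagents that add atoms: 9-borabicyclo[3.3.1]nonane, B1C2CCCC1CCC2 (boron and bicycle in 13 only); hydrogen peroxide, OO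
Why: Hydroboration–oxidation: the bulky borane adds boron to the terminal carbon of the monosubstituted alkene of the diene and leaves the trisubstituted alkene alone, and oxidation with retention gives the homoallylic alcohol.

Step 9
Reactants: 14 (Z)-5-[(tert-butyldimethylsilyl)oxy]-3-methylpent-3-en-1-ol
Product: 15 (Z)-tert-butyl[(5-iodo-3-methylpent-2-en-1-yl)oxy]dimethylsilane
Conditions: I2, PPh3, imidazole, CH2Cl2, 0 °C
Reagents that add atoms: iodine, II
Why: Appel-type iodination of a primary alcohol through the alkoxyphosphonium iodide; neutral conditions leave the silyl ether and the alkene geometry untouched.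

Step 10
Reactants: 15 (Z)-tert-butyl[(5-iodo-3-methylpent-2-en-1-yl)oxy]dimethylsilane; 9 (4aS,8aS)-2,5,5,8a-tetramethyl-7-(phenylsulfonyl)-4a,5,6,7,8,8a-hexahydronaphthalen-1(4H)-one
Product: 18 15-(tert-butyldimethylsilyloxy)-2-(phenylsulfonyl)labda-7,13(Z)-dien-9-ol (C2 and C9 epimers), via homoallylic organolithium 16 (not isolated), via organocerium dichloride 17 (not isolated)
Conditions: 15 (2 equiv), t-BuLi (4 equiv), Et2O, −78 °C; CeCl3 (anhydrous), THF, −78 °C; then 9, −78 → −40 °C; aq. NH4Cl
Reagents that add atoms: tert-butyllithium, [Li]C(C)(C)C (lithium in 16 only); cerium trichloride, Cl[Ce](Cl)Cl (cerium and chlorine in 17 only)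
Why: Iodine–lithium exchange, transmetalation to cerium and 1,2-addition to the enone carbonyl, forming C9–C11. The organocerium reagent is nucleophilic but weakly basic, so it should add to the carbonyl flanked by the quaternary C10 without deprotonating the sulfone α-position or C6; the C9 configuration is immaterial because C9 becomes sp2 in step 12.

Step 11
Reactants: 18 15-(tert-butyldimethylsilyloxy)-2-(phenylsulfonyl)labda-7,13(Z)-dien-9-ol
Product: 19 15-(tert-butyldimethylsilyloxy)labda-7,13(Z)-dien-9-ol (C9 epimers)
Conditions: Na(Hg) (6%), Na2HPO4, MeOH/THF, −20 → 0 °C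
Reagents that add atoms: none
Why: Reductive desulfonylation of a secondary alkyl phenyl sulfone by electron transfer and protonation. This is the one stage of the route without an enone or ester, and the tertiary allylic alcohol, the alkenes and the silyl ether are inert to buffered sodium amalgam.

Step 12
Reactants: 19 15-(tert-butyldimethylsilyloxy)labda-7,13(Z)-dien-9-ol
Product: 20 15-(tert-butyldimethylsilyloxy)labda-8,13(Z)-dien-7-one
Conditions: [C5H5NH][CrO3Cl] (3 equiv), 4 Å molecular sieves, CH2Cl2, rt
Reagents that add atoms: pyridinium chlorochromate, [O-][Cr](=O)(=O)Cl.c1cc[nH+]cc1 (the C7 oxygen)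
Why: Babler–Dauben oxidative 1,3-transposition: the tertiary chromate ester (hexavalent chromium) undergoes a [3,3] shift from C9 to C7 and the secondary allylic chromate is oxidised to the enone, leaving tetravalent chromium. Relief of strain at the congested C9 and formation of the tetrasubstituted conjugated alkene drive the shift.

Step 13
Reactants: 20 15-(tert-butyldimethylsilyloxy)labda-8,13(Z)-dien-7-one
Product: 22 15-(tert-butyldimethylsilyloxy)-6α-hydroxylabda-8,13(Z)-dien-7-one, via potassium 6,8-dien-7-olate 21 (not isolated)
Conditions: KN(SiMe3)2, THF, −78 °C; 2-(phenylsulfonyl)-3-phenyloxaziridine, −78 °C; aq. NH4Cl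
Reagents that add atoms: potassium bis(trimethylsilyl)amide, [K+].C[Si](C)(C)[N-][Si](C)(C)C (potassium in 21 only); 2-(phenylsulfonyl)-3-phenyloxaziridine, O=S(=O)(c1ccccc1)N1OC1c1ccccc1
Why: Kinetic α′-deprotonation at C6 gives the cross-conjugated enolate, which is hydroxylated by the N-sulfonyloxaziridine. The β face of C6 is closed by the syn-axial C10 and C4 methyls, so oxygen enters from the α face, and an enolate oxidant is used instead of a peracid to spare the side-chain alkene.

Step 14
Reactants: 22 15-(tert-butyldimethylsilyloxy)-6α-hydroxylabda-8,13(Z)-dien-7-one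
Product: 23 15-(tert-butyldimethylsilyloxy)labda-8,13(Z)-diene-6α,7β-diol
Conditions: NaBH4, CeCl3·7H2O, MeOH, −78 → −40 °C
Reagents that add atoms: none
Why: Luche 1,2-reduction of the enone; the small hydride attacks C7 along the axial trajectory from the α face and gives the pseudo-equatorial 7β-alcohol. This step removes the C7 carbonyl before C6 is oxidised, so no 6,7-dione is ever formed.

Step 15
Reactants: 23 15-(tert-butyldimethylsilyloxy)labda-8,13(Z)-diene-6α,7β-diol
Product: 24 7α-acetoxy-15-(tert-butyldimethylsilyloxy)labda-8,13(Z)-dien-6α-ol
Conditions: PPh3, DIAD, AcOH, THF, 0 °C → rt; crude product taken directly into step 16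
Reagents that add atoms: acetic acid, CC(=O)O
Why: Mitsunobu esterification with inversion: the allylic C7 oxyphosphonium is displaced by acetate from the α face, the axial direction, while the hindered 6α-hydroxyl cannot be displaced from the blocked β face. SN2′ attack at the fully substituted C9 is disfavoured, and the rigid diequatorial diol cannot reach the anti geometry needed for epoxide closure.

Step 16
Reactants: 24 7α-acetoxy-15-(tert-butyldimethylsilyloxy)labda-8,13(Z)-dien-6α-ol
Product: 25 7α-acetoxy-15-(tert-butyldimethylsilyloxy)labda-8,13(Z)-dien-6-one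
Conditions: Dess–Martin periodinane, NaHCO3, CH2Cl2, 0 °C → rt
Reagents that add atoms: none
Why: Neutral periodinane oxidation of the equatorial secondary alcohol; the buffered, non-basic medium avoids enolisation at C7 or C5 and acetyl migration.

Step 17
Reactants: 25 7α-acetoxy-15-(tert-butyldimethylsilyloxy)labda-8,13(Z)-dien-6-one
Product: 26 7α-acetoxy-15-(tert-butyldimethylsilyloxy)labda-8,13(Z)-dien-6β-ol
Conditions: NaBH4, CeCl3·7H2O, MeOH/THF, −40 → 0 °C
Reagents that add atoms: none
Why: Hydride reduction of the C6 ketone; the β face is shielded by the syn-axial C10 methyl and the β-methyl on C4, so hydride enters from the α face and gives the axial 6β-alcohol. The resulting trans-diaxial hydroxy acetate cannot undergo acyl migration.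

Step 18
Reactants: 26 7α-acetoxy-15-(tert-butyldimethylsilyloxy)labda-8,13(Z)-dien-6β-ol
Product: 27 6β,7α-diacetoxy-15-(tert-butyldimethylsilyloxy)labda-8,13(Z)-diene
Conditions: Ac2O, DMAP, pyridine, 40 °C
Reagents that add atoms: acetic anhydride, CC(=O)OC(C)=O
Why: DMAP-catalysed acylation through the N-acetylpyridinium ion is strong enough for an axial secondary alcohol and does not ionise the allylic C7 acetate.

Step 19
Reactants: 27 6β,7α-diacetoxy-15-(tert-butyldimethylsilyloxy)labda-8,13(Z)-diene
Product: 28 (5S,6S,7S,10S)-6β,7α-diacetoxylabda-8,13(Z)-dien-15-ol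
Conditions: HF·pyridine, pyridine, THF, 0 °C → rt
Reagents that add atoms: none
Why: Fluoride cleavage of the primary silyl ether under buffered, non-basic conditions, which avoids acetate hydrolysis or migration and ionisation of the allylic acetate.

## Compound list

1 | phenyl vinyl sulfone | C=CS(=O)(=O)c1ccccc1 | starting material
2 | 2-(phenylsulfonyl)prop-2-en-1-ol | C=C(CO)S(=O)(=O)c1ccccc1 | intermediate
3 | 3-bromo-2-(phenylsulfonyl)prop-1-ene | C=C(CBr)S(=O)(=O)c1ccccc1 | intermediate
4 | (R)-(−)-carvone | CC(=C)[C@@H]1CC=C(C)C(=O)C1 | starting material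
5 | lithium enolate of carvone (cross-conjugated, C1=C6; formed in the flask, not isolated) | [Li+].CC(=C)[C@@H]1CC=C(C)C([O-])=C1 | intermediate
6 | (5R,6RS)-2,6-dimethyl-5-(prop-1-en-2-yl)cyclohex-2-en-1-one (6-methylcarvone, C6 epimers) | CC(=C)[C@@H]1CC=C(C)C(=O)C1C | intermediate
7 | lithium enolate of 6-methylcarvone (formed in the flask, not isolated) | [Li+].CC(=C)[C@@H]1CC=C(C)C([O-])=C1C | intermediate
8 | (5S,6S)-2,6-dimethyl-6-[2-(phenylsulfonyl)prop-2-en-1-yl]-5-(prop-1-en-2-yl)cyclohex-2-en-1-one (arm trans to isopropenyl) | C1C=C(C)C(=O)[C@@](C)(CC(=C)S(=O)(=O)c2ccccc2)[C@@H]1C(C)=C | intermediate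
9 | (4aS,8aS)-2,5,5,8a-tetramethyl-7-(phenylsulfonyl)-4a,5,6,7,8,8a-hexahydronaphthalen-1(4H)-one (trans fusion, sulfone epimers) | C1C=C(C)C(=O)[C@@]2(C)CC(S(=O)(=O)c3ccccc3)CC(C)(C)[C@H]12 | intermediate
10 | (Z)-3-methylpent-2-en-4-yn-1-ol | C#C/C(C)=C\CO | starting material
11 | (Z)-tert-butyldimethyl[(3-methylpent-2-en-4-yn-1-yl)oxy]silane | C#C/C(C)=C\CO[Si](C)(C)C(C)(C)C | intermediate
12 | (Z)-tert-butyldimethyl[(3-methylpenta-2,4-dien-1-yl)oxy]silane | C=C/C(C)=C\CO[Si](C)(C)C(C)(C)C | intermediate
13 | 9-[(Z)-5-(tert-butyldimethylsilyloxy)-3-methylpent-3-en-1-yl]-9-borabicyclo[3.3.1]nonane (formed in the flask, not isolated) | CC(C)(C)[Si](C)(C)OC/C=C(C)\CCB1C2CCCC1CCC2 | intermediate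
14 | (Z)-5-[(tert-butyldimethylsilyl)oxy]-3-methylpent-3-en-1-ol | OCC/C(C)=C\CO[Si](C)(C)C(C)(C)C | intermediate
15 | (Z)-tert-butyl[(5-iodo-3-methylpent-2-en-1-yl)oxy]dimethylsilane | ICC/C(C)=C\CO[Si](C)(C)C(C)(C)C | intermediate
16 | (Z)-5-(tert-butyldimethylsilyloxy)-3-methylpent-3-en-1-yllithium (formed in the flask, not isolated) | [Li]CC/C(C)=C\CO[Si](C)(C)C(C)(C)C | intermediate
17 | (Z)-5-(tert-butyldimethylsilyloxy)-3-methylpent-3-en-1-ylcerium dichloride (formed in the flask, not isolated) | Cl[Ce](Cl)CC/C(C)=C\CO[Si](C)(C)C(C)(C)C | intermediate
18 | 15-(tert-butyldimethylsilyloxy)-2-(phenylsulfonyl)labda-7,13(Z)-dien-9-ol (C2 and C9 epimers) | C1C=C(C)C(O)(CC/C(C)=C\CO[Si](C)(C)C(C)(C)C)[C@@]2(C)CC(S(=O)(=O)c3ccccc3)CC(C)(C)[C@H]12 | intermediate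
19 | 15-(tert-butyldimethylsilyloxy)labda-7,13(Z)-dien-9-ol (C9 epimers) | C1C=C(C)C(O)(CC/C(C)=C\CO[Si](C)(C)C(C)(C)C)[C@@]2(C)CCCC(C)(C)[C@H]12 | intermediate
20 | 15-(tert-butyldimethylsilyloxy)labda-8,13(Z)-dien-7-one | C1C(=O)C(C)=C(CC/C(C)=C\CO[Si](C)(C)C(C)(C)C)[C@@]2(C)CCCC(C)(C)[C@H]12 | intermediate
21 | potassium 15-(tert-butyldimethylsilyloxy)labda-6,8,13(Z)-trien-7-olate (formed in the flask, not isolated) | [K+].C1=C([O-])C(C)=C(CC/C(C)=C\CO[Si](C)(C)C(C)(C)C)[C@@]2(C)CCCC(C)(C)[C@H]12 | intermediate
22 | 15-(tert-butyldimethylsilyloxy)-6α-hydroxylabda-8,13(Z)-dien-7-one | O[C@H]1C(=O)C(C)=C(CC/C(C)=C\CO[Si](C)(C)C(C)(C)C)[C@@]2(C)CCCC(C)(C)[C@H]12 | intermediate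
23 | 15-(tert-butyldimethylsilyloxy)labda-8,13(Z)-diene-6α,7β-diol | O[C@H]1[C@H](O)C(C)=C(CC/C(C)=C\CO[Si](C)(C)C(C)(C)C)[C@@]2(C)CCCC(C)(C)[C@H]12 | intermediate
24 | 7α-acetoxy-15-(tert-butyldimethylsilyloxy)labda-8,13(Z)-dien-6α-ol | O[C@H]1[C@@H](OC(C)=O)C(C)=C(CC/C(C)=C\CO[Si](C)(C)C(C)(C)C)[C@@]2(C)CCCC(C)(C)[C@H]12 | intermediate
25 | 7α-acetoxy-15-(tert-butyldimethylsilyloxy)labda-8,13(Z)-dien-6-one | O=C1[C@@H](OC(C)=O)C(C)=C(CC/C(C)=C\CO[Si](C)(C)C(C)(C)C)[C@@]2(C)CCCC(C)(C)[C@H]12 | intermediate
26 | 7α-acetoxy-15-(tert-butyldimethylsilyloxy)labda-8,13(Z)-dien-6β-ol | O[C@@H]1[C@@H](OC(C)=O)C(C)=C(CC/C(C)=C\CO[Si](C)(C)C(C)(C)C)[C@@]2(C)CCCC(C)(C)[C@H]12 | intermediate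
27 | 6β,7α-diacetoxy-15-(tert-butyldimethylsilyloxy)labda-8,13(Z)-diene | CC(=O)O[C@@H]1[C@@H](OC(C)=O)C(C)=C(CC/C(C)=C\CO[Si](C)(C)C(C)(C)C)[C@@]2(C)CCCC(C)(C)[C@H]12 | intermediate
28 | (5S,6S,7S,10S)-6β,7α-diacetoxylabda-8,13(Z)-dien-15-ol | CC(=O)O[C@@H]1[C@@H](OC(C)=O)C(C)=C(CC/C(C)=C\CO)[C@@]2(C)CCCC(C)(C)[C@H]12 | target

## Step count and least certain steps

Total: 19 steps. Longest linear sequence: 14 steps, from 10 to 28 through steps 6–19. The chain from 1 through steps 1, 2, 4, 5 and 10–19 is equally long, and the chain from 4 through steps 3–5 and 10–19 has 13 steps.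

**Step 5 (key step).** Hydrogen-atom transfer may go to the vinyl sulfone instead of the isopropenyl group, or the C4 radical may be reduced before it closes, because closure onto a carbon next to the quaternary C10 is slow. Fallback: from 8, Markovnikov addition of HBr (HBr in AcOH, 0 °C) to the isopropenyl group would give the tertiary bromide F1. Slow addition of Bu3SnH with AIBN in benzene at 80 °C would then generate the same C4 radical by bromine abstraction and close ring A in the same 6-endo Giese sense, rejoining the route at 9.

**Step 4.** The enolate may add a second time, to the vinyl sulfone of the product, or alkylate on oxygen, or lose facial selectivity with this very reactive electrophile. Fallback: from 6, the same enolate would be alkylated with 2,3-dibromopropene, an ordinary SN2 allylation with the same anti preference, to give the 2-bromoallyl ketone F2. Coupling of the vinyl bromide with PhSO2Na (CuI, monovalent copper, with sodium L-prolinate, DMSO, 90 °C) would then install the sulfone, rejoining the route at 8.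

**Step 10.** Addition to the carbonyl beside the quaternary C10 may be slow enough for deprotonation at C6 to compete. The homoallylic organometallic may also destroy itself by intramolecular SN2′ expulsion of silanolate, closing a cyclopropane. Fallback: 11 would be deprotonated with n-BuLi to the lithium acetylide F3, a small sp nucleophile without that decomposition path, and added to 9 to give the propargylic carbinol F4. Semi-hydrogenation on Pd/CaCO3 poisoned with Pb(OAc)2 would give the Z,Z-dienyl carbinol F5. Diimide (2-nitrobenzenesulfonylhydrazide, Et3N) would then reduce the disubstituted C11=C12 alkene in preference to the trisubstituted ones, rejoining the route at 18.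

**Step 12.** The tertiary allylic alcohol may ionise and dehydrate to dienes faster than the chromate ester rearranges, and the acidic chromium reagent may attack the silyl ether. Fallback: from 19, a non-oxidative 1,3-transposition catalysed by Ph3SiOReO3 (heptavalent rhenium) in Et2O at 0 °C would give the secondary allylic alcohol F6 (C7 epimers), driven by the tetrasubstituted alkene. Oxidation with MnO2 would rejoin the route at 20.

**Step 15.** The phosphonium may form on the C6 hydroxyl, a cyclic dioxaphosphorane may form across the diol, or the allylic intermediate may eliminate instead of being substituted. Acetyl migration to the cis C6 hydroxyl can also occur if 24 is kept. Fallback: from 22, LiBH(s-Bu)3 in THF at −78 °C would deliver hydride from the equatorial β direction and give the cis 6α,7α-diol F7. Reaction with MeC(OMe)3 and catalytic camphorsulfonic acid would form the cyclic orthoacetate F8. Mild aqueous acetic acid would open it to the axial ester, the usual outcome of orthoester hydrolysis on a cis-diol, rejoining the route at 24.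

## Further compounds

F1 | step 5 | (5R,6S)-5-(2-bromopropan-2-yl)-2,6-dimethyl-6-[2-(phenylsulfonyl)prop-2-en-1-yl]cyclohex-2-en-1-one | C1C=C(C)C(=O)[C@@](C)(CC(=C)S(=O)(=O)c2ccccc2)[C@@H]1C(C)(C)Br
F2 | step 4 | (5S,6S)-6-(2-bromoprop-2-en-1-yl)-2,6-dimethyl-5-(prop-1-en-2-yl)cyclohex-2-en-1-one | C1C=C(C)C(=O)[C@@](C)(CC(=C)Br)[C@@H]1C(C)=C
F3 | step 10 | lithium acetylide of 11 | [Li]C#C/C(C)=C\CO[Si](C)(C)C(C)(C)C
F4 | step 10 | 15-(tert-butyldimethylsilyloxy)-2-(phenylsulfonyl)labda-7,13(Z)-dien-11-yn-9-ol | C1C=C(C)C(O)(C#C/C(C)=C\CO[Si](C)(C)C(C)(C)C)[C@@]2(C)CC(S(=O)(=O)c3ccccc3)CC(C)(C)[C@H]12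
F5 | step 10 | 15-(tert-butyldimethylsilyloxy)-2-(phenylsulfonyl)labda-7,11(Z),13(Z)-trien-9-ol | C1C=C(C)C(O)(/C=C\C(C)=C/CO[Si](C)(C)C(C)(C)C)[C@@]2(C)CC(S(=O)(=O)c3ccccc3)CC(C)(C)[C@H]12
F6 | step 12 | 15-(tert-butyldimethylsilyloxy)labda-8,13(Z)-dien-7-ol (C7 epimers) | C1C(O)C(C)=C(CC/C(C)=C\CO[Si](C)(C)C(C)(C)C)[C@@]2(C)CCCC(C)(C)[C@H]12
F7 | step 15 | 15-(tert-butyldimethylsilyloxy)labda-8,13(Z)-diene-6α,7α-diol | O[C@H]1[C@@H](O)C(C)=C(CC/C(C)=C\CO[Si](C)(C)C(C)(C)C)[C@@]2(C)CCCC(C)(C)[C@H]12
F8 | step 15 | 6α,7α-O-(1-methoxyethylidene) derivative of F7 (cyclic orthoacetate) | O1[C@H]2[C@@H](OC1(C)OC)C(C)=C(CC/C(C)=C\CO[Si](C)(C)C(C)(C)C)[C@@]3(C)CCCC(C)(C)[C@H]23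
A1 | alternative 1 | (5S,6Z,8E)-5-acetoxy-7-[(Z)-5-(tert-butyldimethylsilyloxy)-3-methylpent-3-en-1-yl]-2,6,8-trimethylundeca-2,6,8,10-tetraen-4-one | C=C/C=C(C)/C(CC/C(C)=C\CO[Si](C)(C)C(C)(C)C)=C(C)\[C@H](OC(C)=O)C(=O)C=C(C)C
A2 | alternative 1 | 7α-acetoxy-15-(tert-butyldimethylsilyloxy)labda-1,8,13(Z)-trien-6-one | O=C1[C@@H](OC(C)=O)C(C)=C(CC/C(C)=C\CO[Si](C)(C)C(C)(C)C)[C@@]2(C)C=CCC(C)(C)[C@H]12
A3 | alternative 2 | tert-butyldimethyl{[1-(2,6,6-trimethylcyclohex-1-en-1-yl)vinyl]oxy}silane | C=C(O[Si](C)(C)C(C)(C)C)C1=C(C)CCCC1(C)C
A4 | alternative 2 | 3-(but-2-ynoyl)oxazolidin-2-one | CC#CC(=O)N1CCOC1=O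
A5 | alternative 2 | 3-[6-(tert-butyldimethylsilyloxy)drima-5,8-dien-11-oyl]oxazolidin-2-one | CC(C)(C)[Si](C)(C)OC=1CC(C)=C(C(=O)N3CCOC3=O)[C@@]2(C)CCCC(C)(C)C=12
A6 | alternative 3 | 3-[2-(tert-butyldiphenylsilyloxy)ethyl]-3a,7,7-trimethyl-3a,4,5,6,7,7a-hexahydro-1H-inden-1-yl pivalate (trans fusion, labdane 6β-ester) | CC(C)(C)C(=O)O[C@@H]1C=C(CCO[Si](c3ccccc3)(c3ccccc3)C(C)(C)C)[C@@]2(C)CCCC(C)(C)[C@H]12
A7 | alternative 3 | chloro(methyl)cyclopropane adduct of A6 across C7–C9 (C8 epimers) | CC(C)(C)C(=O)O[C@@H]1C3C(C)(Cl)C3(CCO[Si](c4ccccc4)(c4ccccc4)C(C)(C)C)[C@@]2(C)CCCC(C)(C)[C@H]12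
A8 | alternative 3 | 7α-acetoxy-6β-pivaloyloxy-12-(tert-butyldiphenylsilyloxy)-13,14,15,16-tetranorlabd-8-ene | CC(C)(C)C(=O)O[C@@H]1[C@@H](OC(C)=O)C(C)=C(CCO[Si](c3ccccc3)(c3ccccc3)C(C)(C)C)[C@@]2(C)CCCC(C)(C)[C@H]12
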